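Its constants were set for the occasion; the result is computed.

The ratio I carry through this flask sets the G lost by dimerisation and capture against the G lost by ring closure.

    G → Z (k1 = 0.0847 s⁻¹)
    G ⇌ Q (K2 = 0.41, k2 = 0.133 s⁻¹)
    2 G → G2 (k3 = 104 L mol⁻¹ s⁻¹)
    G + G2 → G.G2 (k4 = 1050 L mol⁻¹ s⁻¹)
    G2 → L (k5 = 0.0474 s⁻¹)
    Z ⇌ E (K6 = 0.168, k6 = 0.0703 s⁻¹)

G 0.50 mM; time 20 min

- percent here means G units held: one G2 or L counts as two
- percent here means G units held: one G.G2 counts as three
- two of one species on the left: rate k times its square, two consumed each time
- the reaction counts as stopped when no species that holds the G changes by six tenths of a point or more over the second half of the time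
- run time (flask): 20 min

- why nothing more happens at 20 min, or that something still does (forward and back rates have come level / all of G has reacted / it is still moving)
- share of the G used up at 20 min
- Z at 20 min, in percent of the G charged
- G.G2 at 20 min, in percent of the G charged
- amount of Z if the flask were left three thousand times as long, in percent of the G charged

At the bench I count each dimerisation as 3 G, two coupling and one catching G2, because at the charge G2 has a half-life of 1.3 s against G, shorter than its 0.24 min on the way to L. This rule stops working where k4[G] falls to k5, at [G] = 0.0451 mM, with 12.7 % of the G and Q pool left.

The pool's half-life by ring closure is 11.5 s, and G and Q relax in 1.52 s, faster than that. So I treat G and Q as a rapid pre-equilibrium: I work with x, the fraction of the pool left, and take [G] as its equilibrium share.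

I call B = 1.31 the dimer load, the G lost through dimerisation and capture per G lost to ring closure at the full pool. B itself holds no x and scales with the charge of G, while the local ratio, Bx, falls as the pool empties. At fraction left x, ring closure takes one part in one plus Bx, and averaging this from the full pool to empty gives the logarithm of one plus B, divided by B. That is 64.0 % of the charge for Z and E together. At the border, ring closure already takes 85.7 % of what leaves.

Z and E relax in 1.42 s, faster than the pool drains, so K6 divides that share. I commit to Z at 54.8 %, and to the same 54.8 % for the long flask. The conversion is 100 %, and G.G2 stays below 36.0 %.

The forecast gives all of G has reacted, conversion 100 %, Z 56 %, slightly above my figure, G.G2 28.5 % and long-time Z 56 %, reasoning that “every sink is irreversible”.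

In this flask all of G has reacted: conversion is 100 %, Z stands at 54.9 %, and the flask left far longer holds Z 54.9 %. It also holds L 7.44 % and G.G2 28.5 % at 20.0 min. The neighbour flask charged with 0.20 mM of G has a dimer load of 0.522, so the same average gives Z 68.9 %. That neighbour flask holds Z 70.2 % at 20.0 min.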